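## Retrosynthetic overview

1. The target is a 4→6-linked dimer of one flavan-3-ol. The interflavan bond (C4 of the upper unit to C6 of the lower unit) is cut last, into a C4 benzylic cation from a benzylated flavan-3,4-diol and the nucleophilic C6 of a benzylated flavan-3-ol. Both halves come from one flav-3-ene (dihydroxylation for the upper half, hydroboration for the lower half), which sets C3 anti to the C2 aryl group.
2. The flav-3-ene comes from an (S)-flavanone by reduction and dehydration. The only reagent-controlled stereocentre of the route is C2, set by asymmetric transfer hydrogenation before ring C exists.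
3. Ring C of the flavanone is disconnected at O1–C8a and C4a–C4 into a ring A aryllithium (lithium on the future C4a, fluorine on the future C8a) and a 4-aryl-β-lactone. In the forward sense the C4a–C8a unit is inserted into the acyl C–O bond of the lactone, a four- to six-membered ring expansion.
4. Enabling feature: in ring C, O1 and C4 sit on the adjacent ring A carbons C8a and C4a and are 1,3-related through C2–C3. At the C4 ketone level O1–C2–C3–C4 is therefore a β-lactone, and the ketone formed at C4a lies ortho to the C8a–F bond and activates it for closure by the C2 oxygen. The bromine/fluorine pattern of the arene places O1 next to the C8 oxygen.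
5. Ring order: rings A and B are bought as arenes; lactone ring (temporary) → ring C of the monomer → union of two monomers → global debenzylation.

Key step: step 7

Assumption: 3-fluorocatechol and 3',4'-bis(benzyloxy)acetophenone are taken as catalogue compounds (the latter is otherwise one benzylation from 3',4'-dihydroxyacetophenone). Flavan numbering (O1, C2, C3, C4, C4a, C5 to C8, C8a; rings A, B, C) is used for both units; the upper unit is the one bonded through C4.

## Route

Step 1
Reactants: 1 3-fluorocatechol (3-fluorobenzene-1,2-diol)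
Product: 2 1,2-bis(benzyloxy)-3-fluorobenzene
Conditions: BnBr (2.3 equiv), K2CO3 (3 equiv), DMF, 60 °C
Reagents that add atoms: benzyl bromide, BrCc1ccccc1
Why: Williamson etherification of both phenols; the fluoride is inert and no stereocentre is involved.

Step 2
Reactants: 2 1,2-bis(benzyloxy)-3-fluorobenzene
Product: 3 1,2-bis(benzyloxy)-4-bromo-3-fluorobenzene
Conditions: NBS (1.05 equiv), MeCN, 0 °C → rt, dark
Reagents that add atoms: N-bromosuccinimide, O=C1CCC(=O)N1Br
Why: Electrophilic aromatic bromination should go para to the benzyloxy group remote from fluorine (the other benzyloxy group is flanked on both sides and twisted out of conjugation), a position that is also ortho to fluorine, so bromine and fluorine end up on the adjacent carbons that become C4a and C8a.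

Step 3
Reactants: 4 1-[3,4-bis(benzyloxy)phenyl]ethan-1-one (3',4'-bis(benzyloxy)acetophenone)
Product: 5 ethyl 3-[3,4-bis(benzyloxy)phenyl]-3-oxopropanoate
Conditions: NaH (2.5 equiv), (EtO)2CO (3 equiv), THF, reflux; aq. HCl
Reagents that add atoms: diethyl carbonate, CCOC(=O)OCC
Why: Crossed Claisen condensation of the ketone enolate with diethyl carbonate, driven by deprotonation of the β-keto ester formed.

Step 4
Reactants: 5 ethyl 3-[3,4-bis(benzyloxy)phenyl]-3-oxopropanoate
Product: 6 ethyl (3S)-3-[3,4-bis(benzyloxy)phenyl]-3-hydroxypropanoate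
Conditions: RuCl[(S,S)-TsDPEN](p-cymene) (1 mol %), HCO2H/Et3N (5:2), DMF, 40 °C
Reagents that add atoms: none
Why: Noyori asymmetric transfer hydrogenation of an aryl ketone; with the (S,S)-TsDPEN ligand the ruthenium hydride should deliver hydrogen to the face that gives the (S) carbinol (aryl group beside the η6-arene, as for acetophenone), which sets the carbon that becomes C2 of both flavan units.

Step 5
Reactants: 6 ethyl (3S)-3-[3,4-bis(benzyloxy)phenyl]-3-hydroxypropanoate
Product: 7 (3S)-3-[3,4-bis(benzyloxy)phenyl]-3-hydroxypropanoic acid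
Conditions: LiOH·H2O (2 equiv), THF/H2O, 0 °C; 1 M HCl to pH 3 at 0 °C
Reagents that add atoms: lithium hydroxide, [Li+].[OH-]
Why: Ester saponification at 0 °C, cold enough to avoid retro-aldol cleavage or dehydration of the β-hydroxy acid; the stereocentre is not touched.

Step 6
Reactants: 7 (3S)-3-[3,4-bis(benzyloxy)phenyl]-3-hydroxypropanoic acid
Product: 9 (4S)-4-[3,4-bis(benzyloxy)phenyl]oxetan-2-one, via mixed sulfonic anhydride 8 (not isolated)
Conditions: PhSO2Cl (2 equiv), pyridine, 0–4 °C; cold work-up, used without chromatography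
Reagents that add atoms: none
Why: β-Lactonisation by carboxyl activation (sulfonyl chloride–pyridine method): the carboxylate is converted into the mixed anhydride 8 and the β-hydroxyl closes the ring by 4-exo-trig acyl substitution, so the C–O bond at the stereocentre is never broken and (S) is retained.

Step 7
Reactants: 3 1,2-bis(benzyloxy)-4-bromo-3-fluorobenzene; 9 (4S)-4-[3,4-bis(benzyloxy)phenyl]oxetan-2-one
Product: 13 (2S)-7,8-bis(benzyloxy)-2-[3,4-bis(benzyloxy)phenyl]-2,3-dihydro-4H-chromen-4-one, via aryllithium 10 (not isolated), via oxetanolate adduct 11 (not isolated), via keto alkoxide 12 (not isolated)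
Conditions: 3, n-BuLi (1.0 equiv), THF, −78 °C; transfer onto 9 in THF, −78 °C; DMPU, −78 → 0 °C; aq. NH4Cl
Reagents that add atoms: none
Why: Proposed new method: bromine–lithium exchange gives the 2-fluoroaryllithium 10, a regiodefined aryne equivalent (nucleophilic at the future C4a, electrophilic at the fluorine-bearing future C8a), which attacks the strained lactone carbonyl to give adduct 11; strain-driven collapse with acyl C–O cleavage sets the C4a–C4 bond and frees the C2 alkoxide 12, which closes ring C by intramolecular SNAr (addition–elimination through a Meisenheimer adduct, 6-exo-trig) at the C8a–F carbon ortho to the new C4 ketone, setting the O1–C8a bond with loss of LiF. The closest known reaction types are the acyl-selective opening of β-lactones by organolithium reagents to β-hydroxy ketones and the alkoxide SNAr cyclisation of 2-fluoroaryl β-hydroxy ketones to chroman-4-ones, merged here so that the lactone is ring-expanded by formal insertion of the C4a–C8a unit into its acyl C–O bond. No new stereocentre is formed; the (S) centre of 9 becomes C2 with retention because neither of its bonds is broken. The step needs acyl rather than alkyl C–O attack, addition rather than α-deprotonation, a single addition, and SNAr faster than retro-aldol cleavage of 12; these are served by the hard aryllithium at −78 °C with inverse addition, the low electrophilicity of the electron-rich aryl ketone in 12, and the ortho-carbonyl activation of the C–F bond assisted by DMPU. Regiochemistry on ring A is fixed by the bromine and fluorine positions of 3, which put O1 beside the C8 benzyloxy group, the orientation that a free 3-alkoxyaryne would not give.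

Step 8
Reactants: 13 (2S)-7,8-bis(benzyloxy)-2-[3,4-bis(benzyloxy)phenyl]-2,3-dihydro-4H-chromen-4-one
Product: 14 (2S,4S)-7,8-bis(benzyloxy)-2-[3,4-bis(benzyloxy)phenyl]-3,4-dihydro-2H-chromen-4-ol
Conditions: NaBH4, CeCl3·7H2O, MeOH/THF, −20 °C
Reagents that add atoms: none
Why: Luche-type 1,2-reduction under non-basic conditions (so that ring C does not open to the chalcone) is expected to give mainly the 2,4-cis alcohol; the C4 configuration is erased in step 9.

Step 9
Reactants: 14 (2S,4S)-7,8-bis(benzyloxy)-2-[3,4-bis(benzyloxy)phenyl]-3,4-dihydro-2H-chromen-4-ol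
Product: 16 (2S)-7,8-bis(benzyloxy)-2-[3,4-bis(benzyloxy)phenyl]-2H-chromene, via sulfamate ester 15 (not isolated)
Conditions: Burgess reagent (1.5 equiv), toluene, rt → 50 °C, dark
Reagents that add atoms: none
Why: Burgess dehydration: the C4 sulfamate 15 (benzylic and para to the C7 oxygen) eliminates with loss of a C3 hydrogen to the styrene-type C3=C4 alkene, the only direction possible, without touching C2.

Step 10
Reactants: 16 (2S)-7,8-bis(benzyloxy)-2-[3,4-bis(benzyloxy)phenyl]-2H-chromene
Product: 17 (2R,3S,4S)-7,8-bis(benzyloxy)-2-[3,4-bis(benzyloxy)phenyl]-3,4-dihydro-2H-chromene-3,4-diol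
Conditions: OsO4 (2 mol %), NMO (1.5 equiv), acetone/H2O, 0 °C → rt
Reagents that add atoms: N-methylmorpholine N-oxide, C[N+]1([O-])CCOCC1; water, O
Why: Upjohn dihydroxylation: OsO4 adds suprafacially ([3+2]) to the C3=C4 bond on the face anti to the C2 aryl group, which sets C3 (S) of the upper unit (2,3-trans) and gives the 3,4-cis diol whose C4 hydroxyl serves only as a leaving group.

Step 11
Reactants: 16 (2S)-7,8-bis(benzyloxy)-2-[3,4-bis(benzyloxy)phenyl]-2H-chromene
Product: 19 (2R,3S)-7,8-bis(benzyloxy)-2-[3,4-bis(benzyloxy)phenyl]-3,4-dihydro-2H-chromen-3-ol, via alkylborane 18 (not isolated)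
Conditions: BH3·THF (1.5 equiv), THF, 0 °C → rt; then 3 M NaOH, 30 % H2O2, 0 °C
Reagents that add atoms: hydrogen peroxide, OO
Why: Brown hydroboration–oxidation: boron adds to C3 (the alkene terminus remote from ring A, reinforced by donation from O1 and the C7 oxygen) on the face anti to the C2 aryl group and is replaced by hydroxyl with retention, giving the 2,3-trans alcohol (3S) with a C4 methylene.

Step 12
Reactants: 17 (2R,3S,4S)-7,8-bis(benzyloxy)-2-[3,4-bis(benzyloxy)phenyl]-3,4-dihydro-2H-chromene-3,4-diol; 19 (2R,3S)-7,8-bis(benzyloxy)-2-[3,4-bis(benzyloxy)phenyl]-3,4-dihydro-2H-chromen-3-ol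
Product: 21 (2R,3S,4S)-7,8-bis(benzyloxy)-2-[3,4-bis(benzyloxy)phenyl]-4-[(2R,3S)-7,8-bis(benzyloxy)-2-[3,4-bis(benzyloxy)phenyl]-3-hydroxy-3,4-dihydro-2H-chromen-6-yl]-3,4-dihydro-2H-chromen-3-ol (octa-O-benzyl ether of the target; same geometry at C4 as the target, the descriptor changes only through a priority change), via C4 benzylic cation 20 (not isolated)
Conditions: Sc(OTf)3 (10 mol %), 19 (3 equiv, excess recovered), CH2Cl2, −40 → 0 °C
Reagents that add atoms: none
Why: Lewis-acid-catalysed Friedel–Crafts alkylation in the manner of a biomimetic flavan-3,4-diol/flavan-3-ol condensation: ionisation of the C4 hydroxyl gives cation 20 (stabilised by O1 and the C7 oxygen), which is captured by C6 of 19 (ortho to its C7 oxygen, para to its O1, C8 being blocked) on the face anti to the C3 hydroxyl, giving the 3,4-trans (2,4-cis) linkage, while the excess of 19 suppresses self-condensation.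

Step 13
Reactants: 21 octa-O-benzyl ether of the target
Product: 22 (2R,3S,4R)-2-(3,4-dihydroxyphenyl)-4-[(2R,3S)-2-(3,4-dihydroxyphenyl)-3,7,8-trihydroxy-3,4-dihydro-2H-chromen-6-yl]-3,4-dihydro-2H-chromene-3,7,8-triol
Conditions: H2 (1 atm), Pd(OH)2/C, THF/MeOH/H2O, rt
Reagents that add atoms: none
Why: Hydrogenolysis of the eight benzyl ethers under neutral conditions, which should leave the doubly benzylic C4–C6 bond, the C2–O1 bonds and all five stereocentres intact.

## Compound list

1 | 3-fluorocatechol | Oc1cccc(F)c1O | starting material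
2 | 1,2-bis(benzyloxy)-3-fluorobenzene | Fc1cccc(OCc2ccccc2)c1OCc1ccccc1 | intermediate
3 | 1,2-bis(benzyloxy)-4-bromo-3-fluorobenzene | Brc1ccc(OCc2ccccc2)c(OCc2ccccc2)c1F | intermediate
4 | 1-[3,4-bis(benzyloxy)phenyl]ethan-1-one | CC(=O)c1ccc(OCc2ccccc2)c(OCc2ccccc2)c1 | starting material
5 | ethyl 3-[3,4-bis(benzyloxy)phenyl]-3-oxopropanoate | CCOC(=O)CC(=O)c1ccc(OCc2ccccc2)c(OCc2ccccc2)c1 | intermediate
6 | ethyl (3S)-3-[3,4-bis(benzyloxy)phenyl]-3-hydroxypropanoate | CCOC(=O)C[C@H](O)c1ccc(OCc2ccccc2)c(OCc2ccccc2)c1 | intermediate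
7 | (3S)-3-[3,4-bis(benzyloxy)phenyl]-3-hydroxypropanoic acid | OC(=O)C[C@H](O)c1ccc(OCc2ccccc2)c(OCc2ccccc2)c1 | intermediate
8 | benzenesulfonic (3S)-3-[3,4-bis(benzyloxy)phenyl]-3-hydroxypropanoic anhydride | O=C(C[C@H](O)c1ccc(OCc2ccccc2)c(OCc2ccccc2)c1)OS(=O)(=O)c1ccccc1 | intermediate
9 | (4S)-4-[3,4-bis(benzyloxy)phenyl]oxetan-2-one | O=C1C[C@@H](c2ccc(OCc3ccccc3)c(OCc3ccccc3)c2)O1 | intermediate
10 | [3,4-bis(benzyloxy)-2-fluorophenyl]lithium | [Li]c1ccc(OCc2ccccc2)c(OCc2ccccc2)c1F | intermediate
11 | lithium (4S)-2-[3,4-bis(benzyloxy)-2-fluorophenyl]-4-[3,4-bis(benzyloxy)phenyl]oxetan-2-olate (both C2 epimers) | [Li+].[O-]C1(c2ccc(OCc3ccccc3)c(OCc3ccccc3)c2F)C[C@@H](c2ccc(OCc3ccccc3)c(OCc3ccccc3)c2)O1 | intermediate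
12 | lithium (1S)-1-[3,4-bis(benzyloxy)phenyl]-3-[3,4-bis(benzyloxy)-2-fluorophenyl]-3-oxopropan-1-olate | [Li+].[O-][C@@H](CC(=O)c1ccc(OCc2ccccc2)c(OCc2ccccc2)c1F)c1ccc(OCc2ccccc2)c(OCc2ccccc2)c1 | intermediate
13 | (2S)-7,8-bis(benzyloxy)-2-[3,4-bis(benzyloxy)phenyl]-2,3-dihydro-4H-chromen-4-one | O=C1C[C@@H](c2ccc(OCc3ccccc3)c(OCc3ccccc3)c2)Oc2c1ccc(OCc1ccccc1)c2OCc1ccccc1 | intermediate
14 | (2S,4S)-7,8-bis(benzyloxy)-2-[3,4-bis(benzyloxy)phenyl]-3,4-dihydro-2H-chromen-4-ol | O[C@H]1C[C@@H](c2ccc(OCc3ccccc3)c(OCc3ccccc3)c2)Oc2c1ccc(OCc1ccccc1)c2OCc1ccccc1 | intermediate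
15 | triethylammonium salt of (2S,4S)-7,8-bis(benzyloxy)-2-[3,4-bis(benzyloxy)phenyl]-3,4-dihydro-2H-chromen-4-yl N-(methoxycarbonyl)sulfamate | COC(=O)[N-]S(=O)(=O)O[C@H]1C[C@@H](c2ccc(OCc3ccccc3)c(OCc3ccccc3)c2)Oc2c1ccc(OCc1ccccc1)c2OCc1ccccc1.CC[NH+](CC)CC | intermediate
16 | (2S)-7,8-bis(benzyloxy)-2-[3,4-bis(benzyloxy)phenyl]-2H-chromene | C1=C[C@@H](c2ccc(OCc3ccccc3)c(OCc3ccccc3)c2)Oc2c1ccc(OCc1ccccc1)c2OCc1ccccc1 | intermediate
17 | (2R,3S,4S)-7,8-bis(benzyloxy)-2-[3,4-bis(benzyloxy)phenyl]-3,4-dihydro-2H-chromene-3,4-diol | O[C@@H]1[C@H](O)[C@@H](c2ccc(OCc3ccccc3)c(OCc3ccccc3)c2)Oc2c1ccc(OCc1ccccc1)c2OCc1ccccc1 | intermediate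
18 | [(2S,3S)-7,8-bis(benzyloxy)-2-[3,4-bis(benzyloxy)phenyl]-3,4-dihydro-2H-chromen-3-yl]borane (boron trans to the C2 aryl group) | C1[C@H](B)[C@@H](c2ccc(OCc3ccccc3)c(OCc3ccccc3)c2)Oc2c1ccc(OCc1ccccc1)c2OCc1ccccc1 | intermediate
19 | (2R,3S)-7,8-bis(benzyloxy)-2-[3,4-bis(benzyloxy)phenyl]-3,4-dihydro-2H-chromen-3-ol | C1[C@H](O)[C@@H](c2ccc(OCc3ccccc3)c(OCc3ccccc3)c2)Oc2c1ccc(OCc1ccccc1)c2OCc1ccccc1 | intermediate
20 | (2R,3S)-7,8-bis(benzyloxy)-2-[3,4-bis(benzyloxy)phenyl]-3-hydroxy-3,4-dihydro-2H-chromen-4-ylium (C2 aryl and C3 hydroxyl trans) | [CH+]1[C@H](O)[C@@H](c2ccc(OCc3ccccc3)c(OCc3ccccc3)c2)Oc2c1ccc(OCc1ccccc1)c2OCc1ccccc1 | intermediate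
21 | (2R,3S,4S)-7,8-bis(benzyloxy)-2-[3,4-bis(benzyloxy)phenyl]-4-[(2R,3S)-7,8-bis(benzyloxy)-2-[3,4-bis(benzyloxy)phenyl]-3-hydroxy-3,4-dihydro-2H-chromen-6-yl]-3,4-dihydro-2H-chromen-3-ol | c1ccccc1COc1ccc([C@H]2Oc3c(ccc(OCc4ccccc4)c3OCc3ccccc3)[C@@H](c3cc4c(c(OCc5ccccc5)c3OCc3ccccc3)O[C@H](c3ccc(OCc5ccccc5)c(OCc5ccccc5)c3)[C@@H](O)C4)[C@@H]2O)cc1OCc1ccccc1 | intermediate
22 | (2R,3S,4R)-2-(3,4-dihydroxyphenyl)-4-[(2R,3S)-2-(3,4-dihydroxyphenyl)-3,7,8-trihydroxy-3,4-dihydro-2H-chromen-6-yl]-3,4-dihydro-2H-chromene-3,7,8-triol | Oc1ccc([C@H]2Oc3c(ccc(O)c3O)[C@@H](c3cc4c(c(O)c3O)O[C@H](c3ccc(O)c(O)c3)[C@@H](O)C4)[C@@H]2O)cc1O | target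

## Step count and risks

Total step count: 13. Longest linear sequence: 10 steps (steps 3, 4, 5, 6, 7, 8, 9, 10, 12, 13; steps 1–2 and step 11 are branches).

Steps most likely to fail:

1. Step 7 (proposed new method). What may go wrong: α-deprotonation or double addition at the lactone, and retro-aldol cleavage or β-elimination of the keto alkoxide before the ring closes, which would lower conversion and erode the enantiopurity of C2. Fallback with known chemistry, starting from 6: aminolysis with MeNHOMe·HCl and i-PrMgCl (THF, −20 °C) should give the Weinreb amide (3S)-3-[3,4-bis(benzyloxy)phenyl]-3-hydroxy-N-methoxy-N-methylpropanamide F1. Addition of aryllithium 10 (2.2 equiv, THF, −78 °C), which stops at the stable chelated adduct, should give after aqueous quench the hydroxy ketone (3S)-3-[3,4-bis(benzyloxy)phenyl]-1-[3,4-bis(benzyloxy)-2-fluorophenyl]-3-hydroxypropan-1-one F2. A separate intramolecular SNAr (K2CO3, DMF, rt) then closes ring C, and the sequence comes back to the route at 13.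

2. Step 6. What may go wrong: decarboxylative fragmentation of the electron-rich 4-aryl lactone during formation or handling, or sulfonylation of the benzylic hydroxyl followed by elimination. Fallback, starting from 7: condensation with 2-methoxypropene (PPTS cat., CH2Cl2, 0 °C) should give the strain-free acyl donor (6S)-6-[3,4-bis(benzyloxy)phenyl]-2,2-dimethyl-1,3-dioxan-4-one F3. F3 is treated with aryllithium 10 at −78 °C and warmed; the adduct opens and loses acetone, which comes back to the route at the keto alkoxide 12, and 12 closes to 13 as in step 7.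

3. Step 12. What may go wrong: self-condensation of the cation with ring A of a second upper unit (oligomer formation), competing attack at C5 of the lower unit, and poor facial selectivity at C4.

Further compounds
F1 | step 7 | (3S)-3-[3,4-bis(benzyloxy)phenyl]-3-hydroxy-N-methoxy-N-methylpropanamide | CON(C)C(=O)C[C@H](O)c1ccc(OCc2ccccc2)c(OCc2ccccc2)c1
F2 | step 7 | (3S)-3-[3,4-bis(benzyloxy)phenyl]-1-[3,4-bis(benzyloxy)-2-fluorophenyl]-3-hydroxypropan-1-one | O[C@@H](CC(=O)c1ccc(OCc2ccccc2)c(OCc2ccccc2)c1F)c1ccc(OCc2ccccc2)c(OCc2ccccc2)c1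
F3 | step 6 | (6S)-6-[3,4-bis(benzyloxy)phenyl]-2,2-dimethyl-1,3-dioxan-4-one | CC1(C)OC(=O)C[C@@H](c2ccc(OCc3ccccc3)c(OCc3ccccc3)c2)O1
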